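**Plan**
- Retrosynthesis: ring C is removed first by cutting C8–C14 and C9–C11 (hydroxycyclobutenone ring expansion of a C9 alkenyl metal), then ring B is stripped of its two side chains by cutting C4–C5 and C10–C1.
- Forward: (R)-carvone supplies ring B as a 5-silyloxy-2-methylcyclohexenone; one operation adds isopropenyl to C5 and the propanoate chain to C10; the C9 ketone becomes the alkenyllithium that builds ring C; oxidation and quinone reduction finish.
- Enabling feature: C5 and the quaternary C10 are neighbours in ring B, C10 carries the methyl and sits next to C9, and C7 (two carbons from C5) carries an oxygen, so C5/C10 map onto the β/α carbons of an enone with a directing group at C7.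
- Stereochemistry: C7 (R) comes from carvone by Criegee rearrangement with retention; it sends the cuprate to the opposite face (C5, S); the C5 isopropenyl then sends the acrylate to the opposite face (C10, S); C7 is finally oxidised to the ketone.
- The ester is taken to a silyl ether before the alkenyllithium is made and is re-oxidised at the end together with C7.

Key step: step 4

Remark: atoms carry abietane-type numbers (chain C1–C3 with the carboxyl at C3, isopropenyl carbon C4, ring B = C5–C10, ring C = C8, C9, C11–C14). Stereocentres left open in 2, 3, 19 and 22 and the enol geometry of 23 are mixtures of no consequence. In step 1 the acetate carbonyl oxygen of 4 is assumed to come from methanol (O-demethylation of the rearranged dioxacarbenium ion by acetate).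

**Step 1**
Reactants: 1 (R)-(−)-carvone
Product: 4 (R)-5-acetoxy-2-methylcyclohex-2-en-1-one, via methoxy hydroperoxide 2 (not isolated), via peracetate 3 (not isolated)
Conditions: O3, CH2Cl2/MeOH, −78 °C; then Ac2O, Et3N, DMAP (cat.), −78 °C → rt
Reagents that add atoms: ozone, O=[O+][O-]; methanol, CO
Why: The electron-rich isopropenyl group is ozonised in preference to the enone double bond, methanol traps the carbonyl oxide as 2, and acetylation to 3 triggers a Criegee rearrangement in which the ring carbon migrates to oxygen with retention, so C7 should keep the R configuration.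

**Step 2**
Reactants: 4 (R)-5-acetoxy-2-methylcyclohex-2-en-1-one
Product: 5 (R)-5-hydroxy-2-methylcyclohex-2-en-1-one
Conditions: K2CO3 (cat.), MeOH, 0 °C
Reagents that add atoms: none
Why: Base-catalysed transesterification of the secondary acetate at 0 °C should outrun enolisation towards C8 and loss of acetate, and the stereocentre is not touched.

**Step 3**
Reactants: 5 (R)-5-hydroxy-2-methylcyclohex-2-en-1-one
Product: 6 (R)-5-(tert-butyldimethylsilyloxy)-2-methylcyclohex-2-en-1-one
Conditions: TBSCl, imidazole, DMF, 0 °C → rt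
Reagents that add atoms: tert-butyldimethylsilyl chloride, CC(C)(C)[Si](C)(C)Cl
Why: Standard imidazole-promoted silylation of a secondary alcohol gives a bulky, non-chelating directing group that survives organocopper and enolate chemistry.

**Step 4**
Reactants: 6 (R)-5-(tert-butyldimethylsilyloxy)-2-methylcyclohex-2-en-1-one; 7 isopropenylmagnesium bromide; 8 tert-butyl acrylate
Product: 10 keto ester (5S,7R,10S), via bromomagnesium enolate 9 (not isolated)
Conditions: 7 (1.3 equiv), CuBr·SMe2 (15 mol %), THF, −78 → −40 °C; then 8 (1.5 equiv), −78 → −20 °C; aq NH4Cl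
Reagents that add atoms: isopropenylmagnesium bromide 7, C=C(C)[Mg]Br; tert-butyl acrylate 8, C=CC(=O)OC(C)(C)C
Why: Transmetalation of the Grignard reagent to copper gives an isopropenylcuprate that adds 1,4 to the enone (C4–C5 bond) and leaves the regiodefined C9–C10 enolate 9, whose tetrasubstituted carbon C10 then adds to the β-carbon of the acrylate (C10–C1 bond), the ester enolate being protonated on quench. The closest known reaction type is the tandem cuprate conjugate addition–Michael trapping (three-component coupling) of 2-methylcyclohex-2-enones. No ring is closed. C5 is controlled by the C7 silyloxy group, because the cuprate attacks axially on the face anti to it, as is general for 5-substituted cyclohexenones, which gives the 5,7-trans (5S) arrangement. C10 is controlled by the new C5 isopropenyl group, which sits pseudoaxial in the enolate to avoid allylic strain with the C10 methyl and shields its own face, so the acrylate bonds trans to it (10S, methyl cis to isopropenyl). The step needs C-alkylation before the enolate equilibrates towards C8; low temperature, the magnesium counter-ion and the bulky tert-butyl ester (no 1,2-addition, no Dieckmann closure, slow oligomerisation) are expected to secure this.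

**Step 5**
Reactants: 10 keto ester
Product: 12 enol triflate ester, via potassium enolate 11 (not isolated)
Conditions: KN(SiMe3)2, THF, −78 °C; then PhNTf2, −78 → −30 °C
Reagents that add atoms: N-phenylbis(trifluoromethanesulfonimide), O=S(=O)(N(c1ccccc1)S(=O)(=O)C(F)(F)F)C(F)(F)F
Why: The ketone can enolise only towards C8 because C10 is quaternary, it is more acidic than the ester, and O-sulfonylation of the cold potassium enolate should be faster than loss of the C7 silanolate or attack on the tert-butyl ester.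

**Step 6**
Reactants: 12 enol triflate ester
Product: 14 triflate alcohol, via aldehyde 13 (not isolated)
Conditions: i-Bu2AlH, CH2Cl2, −78 → 0 °C; aq potassium sodium tartrate (KNaC4H4O6)
Reagents that add atoms: none
Why: i-Bu2AlH reduces the ester through the aldehyde to the primary alcohol without touching the enol triflate, the silyl ether or the alkene, and this removes the one group that would not survive the C9 alkenyllithium of step 10.

**Step 7**
Reactants: 14 triflate alcohol
Product: 15 bis-silyl enol triflate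
Conditions: TBSCl, imidazole, DMF, rt
Reagents that add atoms: tert-butyldimethylsilyl chloride, CC(C)(C)[Si](C)(C)Cl
Why: Routine silylation of the primary alcohol gives the same protecting group as at C7, so both can be removed together in step 12.

**Step 8**
Reactants: 15 bis-silyl enol triflate
Product: 16 alkenyl trimethylstannane
Conditions: Me3SnSnMe3, Pd(PPh3)4 (5 mol %), LiCl, THF, 65 °C
Reagents that add atoms: hexamethylditin, C[Sn](C)(C)[Sn](C)(C)C
Why: Palladium-catalysed stannylation of enol triflates with hexamethylditin (oxidative addition, chloride exchange, Sn–Sn transmetalation, reductive elimination) is established for hindered cycloalkenyl triflates and leaves silyl ethers and the isopropenyl group untouched.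

**Step 9**
Reactants: 17 dimethyl squarate; 18 isopropylmagnesium chloride
Product: 20 3-methoxy-4-(propan-2-yl)cyclobut-3-ene-1,2-dione, via hydroxycyclobutenone 19 (not isolated)
Conditions: THF, −78 °C; 1 M HCl; then 12 M HCl (cat.), CH2Cl2, rt
Reagents that add atoms: isopropylmagnesium chloride 18, CC(C)[Mg]Cl
Why: 1,2-Addition of the Grignard reagent to one squarate carbonyl followed by acid-catalysed loss of methanol from the resulting vinylogous hemiketal is the standard route to 3-alkyl-4-alkoxycyclobutenediones.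

**Step 10**
Reactants: 16 alkenyl trimethylstannane; 20 3-methoxy-4-(propan-2-yl)cyclobut-3-ene-1,2-dione
Product: 22 alkenyl hydroxycyclobutenone, via alkenyllithium 21 (not isolated)
Conditions: MeLi, THF, −78 → −20 °C; then 20 in THF, −78 °C; aq NH4Cl
Reagents that add atoms: none
Why: Tin–lithium exchange gives the C9 alkenyllithium, which adds 1,2 to the more electrophilic carbonyl of 20 (the one next to the methoxy-bearing carbon, the other being a vinylogous ester), so that C9 ends up on the carbinol carbon that becomes C11; the new carbinol centre is lost in step 11.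

**Step 11**
Reactants: 22 alkenyl hydroxycyclobutenone
Product: 25 quinone bis-silyl ether, via dienylketene 23 (not isolated), via hydroquinone 24 (not isolated)
Conditions: p-xylene, 138 °C; then Ag2O, Et2O, rt
Reagents that add atoms: none
Why: In this Moore rearrangement, conrotatory ring opening with the hydroxyl rotating outward gives dienylketene 23, six-electron electrocyclisation of the ketene carbon onto C8 and tautomerisation give hydroquinone 24 (C8–C14 bond, ring C), and Ag2O converts the air-sensitive hydroquinone into the isolable quinone.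

**Step 12**
Reactants: 25 quinone bis-silyl ether
Product: 26 quinone diol
Conditions: 48% aq HF, MeCN, 0 °C → rt
Reagents that add atoms: none
Why: Aqueous HF in acetonitrile cleaves primary and secondary silyl ethers without base, which the methoxyquinone would not tolerate, and the 7-hydroxy quinone motif is stable, as in the natural 7-hydroxyroyleanones.

**Step 13**
Reactants: 26 quinone diol
Product: 28 keto acid quinone, via keto aldehyde 27 (not isolated)
Conditions: Jones reagent (CrO3, H2SO4, H2O), acetone, 0 °C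
Reagents that add atoms: water, O (second carboxyl oxygen, through the aldehyde hydrate)
Why: Jones oxidation takes the C7 alcohol to the ketone and the primary alcohol through the aldehyde hydrate to the acid, while the quinone is already fully oxidised and C5, being β to the new ketone, cannot epimerise.

**Step 14**
Reactants: 28 keto acid quinone
Product: 29 target hydroquinone keto acid (CNP0249049.1)
Conditions: Na2S2O4, THF/H2O, rt (degassed)
Reagents that add atoms: none
Why: Dithionite reduces the quinone selectively to the hydroquinone, leaving the aryl ketone, acid and alkene alone, and the product should be stabilised by the hydrogen bond from the C14 hydroxyl to the C7 carbonyl.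

**Compound list**
1 | (R)-(−)-carvone, (5R)-2-methyl-5-(prop-1-en-2-yl)cyclohex-2-en-1-one | CC1=CC[C@@H](C(C)=C)CC1=O | starting material
2 | (5R)-5-(1-hydroperoxy-1-methoxyethyl)-2-methylcyclohex-2-en-1-one | CC1=CC[C@@H](C(C)(OC)OO)CC1=O | intermediate (not isolated)
3 | 1-methoxy-1-[(1R)-4-methyl-5-oxocyclohex-3-en-1-yl]ethyl peracetate | CC1=CC[C@@H](C(C)(OC)OOC(C)=O)CC1=O | intermediate (not isolated)
4 | (R)-5-acetoxy-2-methylcyclohex-2-en-1-one | CC1=CC[C@@H](OC(C)=O)CC1=O | intermediate
5 | (R)-5-hydroxy-2-methylcyclohex-2-en-1-one | CC1=CC[C@@H](O)CC1=O | intermediate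
6 | (R)-5-(tert-butyldimethylsilyloxy)-2-methylcyclohex-2-en-1-one | CC1=CC[C@@H](O[Si](C)(C)C(C)(C)C)CC1=O | intermediate (key-step precursor)
7 | isopropenylmagnesium bromide | C=C(C)[Mg]Br | starting material
8 | tert-butyl acrylate | C=CC(=O)OC(C)(C)C | starting material
9 | bromomagnesium (3S,5R)-5-(tert-butyldimethylsilyloxy)-2-methyl-3-(prop-1-en-2-yl)cyclohex-1-en-1-olate | C=C(C)[C@@H]1C[C@@H](O[Si](C)(C)C(C)(C)C)CC(O[Mg]Br)=C1C | intermediate (not isolated)
10 | tert-butyl 3-[(1S,2S,4R)-4-(tert-butyldimethylsilyloxy)-1-methyl-6-oxo-2-(prop-1-en-2-yl)cyclohexyl]propanoate | C=C(C)[C@@H]1C[C@@H](O[Si](C)(C)C(C)(C)C)CC(=O)[C@@]1(C)CCC(=O)OC(C)(C)C | intermediate (key-step product)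
11 | potassium enolate of 10 (C8=C9 enolate) | C=C(C)[C@@H]1C[C@@H](O[Si](C)(C)C(C)(C)C)C=C(O[K])[C@@]1(C)CCC(=O)OC(C)(C)C | intermediate (not isolated)
12 | tert-butyl 3-[(1S,4R,6S)-4-(tert-butyldimethylsilyloxy)-1-methyl-6-(prop-1-en-2-yl)-2-(trifluoromethanesulfonyloxy)cyclohex-2-en-1-yl]propanoate | C=C(C)[C@@H]1C[C@@H](O[Si](C)(C)C(C)(C)C)C=C(OS(=O)(=O)C(F)(F)F)[C@@]1(C)CCC(=O)OC(C)(C)C | intermediate
13 | 3-[(1S,4R,6S)-4-(tert-butyldimethylsilyloxy)-1-methyl-6-(prop-1-en-2-yl)-2-(trifluoromethanesulfonyloxy)cyclohex-2-en-1-yl]propanal | C=C(C)[C@@H]1C[C@@H](O[Si](C)(C)C(C)(C)C)C=C(OS(=O)(=O)C(F)(F)F)[C@@]1(C)CCC=O | intermediate (not isolated)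
14 | (3R,5S,6S)-3-(tert-butyldimethylsilyloxy)-6-(3-hydroxypropyl)-6-methyl-5-(prop-1-en-2-yl)cyclohex-1-en-1-yl trifluoromethanesulfonate | C=C(C)[C@@H]1C[C@@H](O[Si](C)(C)C(C)(C)C)C=C(OS(=O)(=O)C(F)(F)F)[C@@]1(C)CCCO | intermediate
15 | (3R,5S,6S)-3-(tert-butyldimethylsilyloxy)-6-[3-(tert-butyldimethylsilyloxy)propyl]-6-methyl-5-(prop-1-en-2-yl)cyclohex-1-en-1-yl trifluoromethanesulfonate | C=C(C)[C@@H]1C[C@@H](O[Si](C)(C)C(C)(C)C)C=C(OS(=O)(=O)C(F)(F)F)[C@@]1(C)CCCO[Si](C)(C)C(C)(C)C | intermediate
16 | [(3R,5S,6S)-3-(tert-butyldimethylsilyloxy)-6-[3-(tert-butyldimethylsilyloxy)propyl]-6-methyl-5-(prop-1-en-2-yl)cyclohex-1-en-1-yl]trimethylstannane | C=C(C)[C@@H]1C[C@@H](O[Si](C)(C)C(C)(C)C)C=C([Sn](C)(C)C)[C@@]1(C)CCCO[Si](C)(C)C(C)(C)C | intermediate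
17 | dimethyl squarate, 3,4-dimethoxycyclobut-3-ene-1,2-dione | COC1=C(OC)C(=O)C1=O | starting material
18 | isopropylmagnesium chloride | CC(C)[Mg]Cl | starting material
19 | 4-hydroxy-2,3-dimethoxy-4-(propan-2-yl)cyclobut-2-en-1-one | COC1=C(OC)C(O)(C(C)C)C1=O | intermediate (not isolated)
20 | 3-methoxy-4-(propan-2-yl)cyclobut-3-ene-1,2-dione | COC1=C(C(C)C)C(=O)C1=O | intermediate
21 | C9 alkenyllithium from 16 | C=C(C)[C@@H]1C[C@@H](O[Si](C)(C)C(C)(C)C)C=C([Li])[C@@]1(C)CCCO[Si](C)(C)C(C)(C)C | intermediate (not isolated)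
22 | 4-[(3R,5S,6S)-3-(tert-butyldimethylsilyloxy)-6-[3-(tert-butyldimethylsilyloxy)propyl]-6-methyl-5-(prop-1-en-2-yl)cyclohex-1-en-1-yl]-4-hydroxy-3-methoxy-2-(propan-2-yl)cyclobut-2-en-1-one | C=C(C)[C@@H]1C[C@@H](O[Si](C)(C)C(C)(C)C)C=C(C2(O)C(OC)=C(C(C)C)C2=O)[C@@]1(C)CCCO[Si](C)(C)C(C)(C)C | intermediate
23 | 4-(cyclohexenyl)-4-hydroxy-3-methoxy-2-(propan-2-yl)buta-1,3-dien-1-one (dienylketene from 22) | C=C(C)[C@@H]1C[C@@H](O[Si](C)(C)C(C)(C)C)C=C(C(O)=C(OC)C(C(C)C)=C=O)[C@@]1(C)CCCO[Si](C)(C)C(C)(C)C | intermediate (not isolated)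
24 | (5S,6S,8R)-8-(tert-butyldimethylsilyloxy)-5-[3-(tert-butyldimethylsilyloxy)propyl]-3-methoxy-5-methyl-2-(propan-2-yl)-6-(prop-1-en-2-yl)-5,6,7,8-tetrahydronaphthalene-1,4-diol | C=C(C)[C@@H]1C[C@@H](O[Si](C)(C)C(C)(C)C)c2c(O)c(C(C)C)c(OC)c(O)c2[C@@]1(C)CCCO[Si](C)(C)C(C)(C)C | intermediate (not isolated)
25 | (5S,6S,8R)-8-(tert-butyldimethylsilyloxy)-5-[3-(tert-butyldimethylsilyloxy)propyl]-3-methoxy-5-methyl-2-(propan-2-yl)-6-(prop-1-en-2-yl)-5,6,7,8-tetrahydronaphthalene-1,4-dione | C=C(C)[C@@H]1C[C@@H](O[Si](C)(C)C(C)(C)C)C2=C(C(=O)C(OC)=C(C(C)C)C2=O)[C@@]1(C)CCCO[Si](C)(C)C(C)(C)C | intermediate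
26 | (5S,6S,8R)-8-hydroxy-5-(3-hydroxypropyl)-3-methoxy-5-methyl-2-(propan-2-yl)-6-(prop-1-en-2-yl)-5,6,7,8-tetrahydronaphthalene-1,4-dione | C=C(C)[C@@H]1C[C@@H](O)C2=C(C(=O)C(OC)=C(C(C)C)C2=O)[C@@]1(C)CCCO | intermediate
27 | 3-[(1S,2S)-7-methoxy-1-methyl-4,5,8-trioxo-6-(propan-2-yl)-2-(prop-1-en-2-yl)-1,2,3,4,5,8-hexahydronaphthalen-1-yl]propanal | C=C(C)[C@@H]1CC(=O)C2=C(C(=O)C(OC)=C(C(C)C)C2=O)[C@@]1(C)CCC=O | intermediate (not isolated)
28 | 3-[(1S,2S)-7-methoxy-1-methyl-4,5,8-trioxo-6-(propan-2-yl)-2-(prop-1-en-2-yl)-1,2,3,4,5,8-hexahydronaphthalen-1-yl]propanoic acid | C=C(C)[C@@H]1CC(=O)C2=C(C(=O)C(OC)=C(C(C)C)C2=O)[C@@]1(C)CCC(=O)O | intermediate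
29 | 3-[(1S,2S)-5,8-dihydroxy-7-methoxy-1-methyl-4-oxo-6-(propan-2-yl)-2-(prop-1-en-2-yl)-1,2,3,4-tetrahydronaphthalen-1-yl]propanoic acid | C=C(C)[C@@H]1CC(=O)c2c(O)c(C(C)C)c(OC)c(O)c2[C@@]1(C)CCC(=O)O | target

**Count**
Total steps: 14. Longest linear sequence: 13 steps (steps 1–8 and 10–14 from (R)-carvone); step 9 is a one-step side branch.

**Steps most likely to fail**

Step 4. The Michael trapping of the congested tetrasubstituted magnesium enolate may be slower than oligomerisation of the acrylate, or than proton transfer to C8 followed by loss of the C7 silanolate; facial selectivity at C10 may also erode. The fallback separates the two bond formations and uses an alkylation in place of the Michael addition. It sets out from 6 and comes back at 15.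
- The same copper-catalysed addition of 7 is run with Me3SiCl and gives trimethylsilyl enol ether F1.
- MeLi (THF, 0 °C) regenerates the regiodefined lithium enolate F2, and allyl iodide alkylates it at C10 trans to the isopropenyl group to give allyl ketone F3.
- Disiamylborane, which prefers the monosubstituted alkene over the isopropenyl group and the hindered ketone, gives alkylborane F4; NaBO3·4H2O oxidises it to hydroxy ketone F5.
- Silylation (TBSCl, imidazole) gives bis-silyl ketone F6; KN(SiMe3)2 forms potassium enolate F7, and PhNTf2 gives 15. The ester reduction of step 6 is no longer needed.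

Step 10. Tin–lithium exchange at C9, next to the quaternary carbon, may stay incomplete, and the remaining methyllithium would then consume dione 20; addition of the bulky nucleophile may also be slow. The fallback makes the nucleophile by halogen–metal exchange. It sets out from 16 and comes back at 22.
- I2 (CH2Cl2, 0 °C) converts 16 into alkenyl iodide F8.
- Two equivalents of t-BuLi (Et2O, −78 °C) give 21 irreversibly and with no other alkyllithium present; addition to 20 as before gives 22.

Step 13. Holding the acylquinone in aqueous chromic acid until the side chain is fully oxidised may cause acid-induced migration of the isopropenyl double bond, redox tautomerism across C5–C7, or over-oxidation. The fallback separates the two oxidations so that the C7 ketone is formed last under neutral conditions. It sets out from 25 and comes back at 28.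
- The primary silyl ether alone is cleaved (HF·pyridine buffered with pyridine, THF, 0 °C) to give primary alcohol F9.
- TEMPO (cat.) with PhI(OAc)2 in aqueous MeCN oxidises it to silyloxy acid F10.
- Aqueous HF in MeCN removes the C7 silyl group to give hydroxy acid F11, and Dess–Martin periodinane gives 28.

**Further compounds**
F1 | step 4 | tert-butyldimethyl{[(1R,5S)-4-methyl-5-(prop-1-en-2-yl)-3-(trimethylsilyloxy)cyclohex-3-en-1-yl]oxy}silane | C=C(C)[C@@H]1C[C@@H](O[Si](C)(C)C(C)(C)C)CC(O[Si](C)(C)C)=C1C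
F2 | step 4 | lithium (3S,5R)-5-(tert-butyldimethylsilyloxy)-2-methyl-3-(prop-1-en-2-yl)cyclohex-1-en-1-olate | C=C(C)[C@@H]1C[C@@H](O[Si](C)(C)C(C)(C)C)CC(O[Li])=C1C
F3 | step 4 | (2S,3S,5R)-5-(tert-butyldimethylsilyloxy)-2-methyl-2-(prop-2-en-1-yl)-3-(prop-1-en-2-yl)cyclohexan-1-one | C=C(C)[C@@H]1C[C@@H](O[Si](C)(C)C(C)(C)C)CC(=O)[C@@]1(C)CC=C
F4 | step 4 | bis(3-methylbutan-2-yl){3-[(1S,2S,4R)-4-(tert-butyldimethylsilyloxy)-1-methyl-6-oxo-2-(prop-1-en-2-yl)cyclohexyl]propyl}borane | C=C(C)[C@@H]1C[C@@H](O[Si](C)(C)C(C)(C)C)CC(=O)[C@@]1(C)CCCB(C(C)C(C)C)C(C)C(C)C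
F5 | step 4 | (2S,3S,5R)-5-(tert-butyldimethylsilyloxy)-2-(3-hydroxypropyl)-2-methyl-3-(prop-1-en-2-yl)cyclohexan-1-one | C=C(C)[C@@H]1C[C@@H](O[Si](C)(C)C(C)(C)C)CC(=O)[C@@]1(C)CCCO
F6 | step 4 | (2S,3S,5R)-5-(tert-butyldimethylsilyloxy)-2-[3-(tert-butyldimethylsilyloxy)propyl]-2-methyl-3-(prop-1-en-2-yl)cyclohexan-1-one | C=C(C)[C@@H]1C[C@@H](O[Si](C)(C)C(C)(C)C)CC(=O)[C@@]1(C)CCCO[Si](C)(C)C(C)(C)C
F7 | step 4 | potassium enolate of F6 (C8=C9 enolate) | C=C(C)[C@@H]1C[C@@H](O[Si](C)(C)C(C)(C)C)C=C(O[K])[C@@]1(C)CCCO[Si](C)(C)C(C)(C)C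
F8 | step 10 | tert-butyl{3-[(1S,4R,6S)-4-(tert-butyldimethylsilyloxy)-2-iodo-1-methyl-6-(prop-1-en-2-yl)cyclohex-2-en-1-yl]propoxy}dimethylsilane | C=C(C)[C@@H]1C[C@@H](O[Si](C)(C)C(C)(C)C)C=C(I)[C@@]1(C)CCCO[Si](C)(C)C(C)(C)C
F9 | step 13 | (5S,6S,8R)-8-(tert-butyldimethylsilyloxy)-5-(3-hydroxypropyl)-3-methoxy-5-methyl-2-(propan-2-yl)-6-(prop-1-en-2-yl)-5,6,7,8-tetrahydronaphthalene-1,4-dione | C=C(C)[C@@H]1C[C@@H](O[Si](C)(C)C(C)(C)C)C2=C(C(=O)C(OC)=C(C(C)C)C2=O)[C@@]1(C)CCCO
F10 | step 13 | 3-[(1S,2S,4R)-4-(tert-butyldimethylsilyloxy)-7-methoxy-1-methyl-5,8-dioxo-6-(propan-2-yl)-2-(prop-1-en-2-yl)-1,2,3,4,5,8-hexahydronaphthalen-1-yl]propanoic acid | C=C(C)[C@@H]1C[C@@H](O[Si](C)(C)C(C)(C)C)C2=C(C(=O)C(OC)=C(C(C)C)C2=O)[C@@]1(C)CCC(=O)O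
F11 | step 13 | 3-[(1S,2S,4R)-4-hydroxy-7-methoxy-1-methyl-5,8-dioxo-6-(propan-2-yl)-2-(prop-1-en-2-yl)-1,2,3,4,5,8-hexahydronaphthalen-1-yl]propanoic acid | C=C(C)[C@@H]1C[C@@H](O)C2=C(C(=O)C(OC)=C(C(C)C)C2=O)[C@@]1(C)CCC(=O)O
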